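**Retrosynthetic overview**

1. Target ⇐ peracid epoxidation of the 1(10)E-olefin of a germacra-1(10),4(15),11(13)-trien-12,6-olide as the last step; the C3 acetate and C8 angelate are installed before it.
2. Ten-membered carbocycle ⇐ Nozaki–Hiyama–Kishi closure of the C3–C4 bond (2-bromoalkene onto aldehyde).
3. Seco chain ⇐ indium Barbier union forming C7–C8 (creates the α-methylene-γ-lactone, C7 and C8) between an 8-carbon bromomethyl-butenolide (C4–C7, C11–C13, C15) and a 7-carbon aldehyde (C8–C10, C14, C1–C3).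
4. Butenolide ⇐ RCM of a 2-(bromomethyl)acrylate whose C5/C6 diol unit comes from a Brown γ-alkoxyallylboration of 2-bromoacrolein; aldehyde ⇐ Negishi carboalumination of but-3-yn-1-ol, then oxirane opening.
5. Ring order: butenolide (RCM) → α-methylene lactone (double bond transposed in the Barbier step) → carbocycle (Ni/Cr) → epoxide.

Assumption: germacranolide numbering is used in names and comments (ring C1–C10, lactone C12(=O)–C11(=C13), C14 = methyl on C10, C15 = methylene on C4); the enantiomer written in the SMILES is the one made.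

**Western fragment**

Step 1
Reactants: 1 prop-2-enal (acrolein)
Product: 3 2-bromoprop-2-enal, via dibromoaldehyde 2 (not isolated)
Conditions: Br2, CH2Cl2, −78 °C; then Et3N, −78 → 0 °C
Reagents that add atoms: bromine BrBr
Why: Bromine addition to the enal followed by amine-induced dehydrobromination (addition–elimination) gives the α-bromo enal; no stereocentre is formed.

Step 2
Reactants: 4 prop-2-en-1-ol (allyl alcohol)
Product: 5 3-(methoxymethoxy)prop-1-ene
Conditions: MOMCl, i-Pr2NEt, CH2Cl2, 0 °C → rt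
Reagents that add atoms: chloromethyl methyl ether COCCl
Why: Williamson-type O-alkylation (MOM protection) of a primary alcohol; no stereocentre.

Step 3
Reactants: 5 3-(methoxymethoxy)prop-1-ene; 3 2-bromoprop-2-enal
Product: 9 (3R,4S)-2-bromo-4-(methoxymethoxy)hexa-1,5-dien-3-ol, via allyllithium 6 (not isolated), via allylborane 7 (not isolated), via borinate ester 8 (not isolated)
Conditions: 5, s-BuLi, THF, −78 °C; (+)-Ipc2BOMe [from (−)-α-pinene]; BF3·OEt2; then 3, −78 °C; NaOH, H2O2, 0 °C → rt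
Reagents that add atoms: none
Why: Brown asymmetric γ-alkoxyallylboration: the Z-alkoxyallylborane reacts through a chair Zimmerman–Traxler transition state, so Z geometry gives the syn (threo) diol monoether, and the isopinocampheyl groups direct the allyl unit to the Re face of the aldehyde, setting C5 (3R here because of the bromine priority) and C6 (4S).

Step 4
Reactants: 9 (3R,4S)-2-bromo-4-(methoxymethoxy)hexa-1,5-dien-3-ol
Product: 10 {[(3R,4S)-2-bromo-4-(methoxymethoxy)hexa-1,5-dien-3-yl]oxy}(tert-butyl)dimethylsilane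
Conditions: TBSCl, imidazole, DMF, rt → 40 °C
Reagents that add atoms: tert-butyldimethylsilyl chloride CC(C)(C)[Si](C)(C)Cl
Why: Silylation of the secondary alcohol under imidazole catalysis (no silyl triflate, so the MOM acetal is safe); the C–O bond is not touched, so configuration is retained.

Step 5
Reactants: 10 {[(3R,4S)-2-bromo-4-(methoxymethoxy)hexa-1,5-dien-3-yl]oxy}(tert-butyl)dimethylsilane
Product: 12 (3S,4R)-5-bromo-4-{[tert-butyl(dimethyl)silyl]oxy}hexa-1,5-dien-3-ol, via bromomethyl ether 11 (not isolated)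
Conditions: Me2BBr, CH2Cl2, −78 °C; then sat. aq NaHCO3/THF
Reagents that add atoms: none
Why: Guindon acetal cleavage: the boron bromide ionises only the MOM acetal at −78 °C to a bromomethyl ether that is hydrolysed on quench, leaving the secondary TBS ether, both alkenes and both stereocentres untouched.

Step 6
Reactants: 13 2-(bromomethyl)prop-2-enoic acid
Product: 14 2-(bromomethyl)prop-2-enoyl chloride
Conditions: (COCl)2, DMF (cat.), CH2Cl2, 0 °C → rt; volatiles removed, used directly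
Reagents that add atoms: oxalyl chloride O=C(Cl)C(=O)Cl
Why: Vilsmeier-catalysed acid chloride formation; avoids carbodiimide/DMAP, which would attack the allylic bromide.

Step 7
Reactants: 12 (3S,4R)-5-bromo-4-{[tert-butyl(dimethyl)silyl]oxy}hexa-1,5-dien-3-ol; 14 2-(bromomethyl)prop-2-enoyl chloride
Product: 15 (3S,4R)-5-bromo-4-{[tert-butyl(dimethyl)silyl]oxy}hexa-1,5-dien-3-yl 2-(bromomethyl)prop-2-enoate
Conditions: 2,6-lutidine, CH2Cl2, −20 → 0 °C
Reagents that add atoms: none
Why: O-acylation with an acid chloride and a hindered, non-nucleophilic base (no SN2′ on the allylic bromide); the carbinol C–O bond is retained.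

Step 8
Reactants: 15 (3S,4R)-5-bromo-4-{[tert-butyl(dimethyl)silyl]oxy}hexa-1,5-dien-3-yl 2-(bromomethyl)prop-2-enoate
Product: 16 (5S)-3-(bromomethyl)-5-[(1R)-2-bromo-1-{[tert-butyl(dimethyl)silyl]oxy}prop-2-en-1-yl]furan-2(5H)-one
Conditions: second-generation Hoveyda–Grubbs catalyst (10 mol%), toluene, 80 °C, argon sparge
Reagents that add atoms: none
Why: Ring-closing metathesis between the vinyl group and the acrylate closes the five-membered butenolide; the 1,1-disubstituted bromoalkene is metathesis-inert and no stereocentre is involved.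

**Eastern fragment**

Step 9
Reactants: 17 but-3-yn-1-ol
Product: 18 1-[(but-3-yn-1-yloxy)methyl]-4-methoxybenzene
Conditions: NaH, 4-methoxybenzyl chloride, Bu4NI (cat.), THF/DMF, 0 °C → rt
Reagents that add atoms: 4-methoxybenzyl chloride COc1ccc(CCl)cc1
Why: Williamson etherification (PMB protection); the alkoxide forms selectively over the far less acidic alkyne C–H.

Step 10
Reactants: 18 1-[(but-3-yn-1-yloxy)methyl]-4-methoxybenzene
Product: 20 1-({[(3E)-4-iodo-3-methylbut-3-en-1-yl]oxy}methyl)-4-methoxybenzene, via alkenylalane 19 (not isolated)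
Conditions: Me3Al, Cp2ZrCl2 (25 mol%), CH2Cl2, 0 °C → rt; then I2, THF, −30 → 0 °C
Reagents that add atoms: trimethylaluminium C[Al](C)C; iodine II
Why: Negishi zirconium-catalysed carboalumination adds methyl and aluminium syn across the terminal alkyne (methyl at the internal carbon) and iodinolysis proceeds with retention, fixing the E trisubstituted olefin (C10=C1, C14 methyl).

Step 11
Reactants: 20 1-({[(3E)-4-iodo-3-methylbut-3-en-1-yl]oxy}methyl)-4-methoxybenzene; 21 oxirane
Product: 23 (3E)-6-[(4-methoxybenzyl)oxy]-4-methylhex-3-en-1-ol, via alkenyllithium 22 (not isolated)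
Conditions: t-BuLi (2.1 equiv), Et2O, −78 °C; then 21, −78 → 0 °C; H2O
Reagents that add atoms: none
Why: Iodine–lithium exchange with retention of olefin geometry, then SN2 opening of oxirane by the alkenyllithium, adds C2–C3 as a two-carbon primary alcohol.

Step 12
Reactants: 23 (3E)-6-[(4-methoxybenzyl)oxy]-4-methylhex-3-en-1-ol
Product: 24 triethyl({(3E)-6-[(4-methoxybenzyl)oxy]-4-methylhex-3-en-1-yl}oxy)silane
Conditions: Et3SiCl, imidazole, CH2Cl2, 0 °C
Reagents that add atoms: chlorotriethylsilane CC[Si](Cl)(CC)CC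
Why: Silylation of the primary alcohol; the TES ether is later removable in the presence of the secondary TBS ether.

Step 13
Reactants: 24 triethyl({(3E)-6-[(4-methoxybenzyl)oxy]-4-methylhex-3-en-1-yl}oxy)silane
Product: 25 (3E)-3-methyl-6-[(triethylsilyl)oxy]hex-3-en-1-ol
Conditions: DDQ, CH2Cl2/pH 7 buffer, 0 °C
Reagents that add atoms: none
Why: Oxidative PMB cleavage (hydride abstraction by DDQ, hydrolysis of the oxocarbenium ion); buffered, so the TES ether survives.

Step 14
Reactants: 25 (3E)-3-methyl-6-[(triethylsilyl)oxy]hex-3-en-1-ol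
Product: 26 (3E)-3-methyl-6-[(triethylsilyl)oxy]hex-3-enal
Conditions: Dess–Martin periodinane, pyridine, CH2Cl2, 0 °C; used crude
Reagents that add atoms: none
Why: Dess–Martin oxidation under buffered, amine-light conditions gives the β,γ-unsaturated aldehyde without migration of the olefin into conjugation.

**Union and endgame**

Step 15
Reactants: 16 (5S)-3-(bromomethyl)-5-[(1R)-2-bromo-1-{[tert-butyl(dimethyl)silyl]oxy}prop-2-en-1-yl]furan-2(5H)-one; 26 (3E)-3-methyl-6-[(triethylsilyl)oxy]hex-3-enal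
Product: 28 (4R,5S)-5-[(1R)-2-bromo-1-{[tert-butyl(dimethyl)silyl]oxy}prop-2-en-1-yl]-4-{(1S,3E)-1-hydroxy-3-methyl-6-[(triethylsilyl)oxy]hex-3-en-1-yl}-3-methylideneoxolan-2-one, via allylindium bromide 27 (not isolated)
Conditions: indium powder, THF/H2O (3:1), 0 °C → rt
Reagents that add atoms: none
Why: Indium Barbier allylation (γ-selective SE2′ addition through a closed six-membered transition state): the C7–C8 bond forms on the butenolide face anti to the bulky C6 side chain (6,7-trans, 7R), and because the ring locks the allyl unit in an E-crotyl-like geometry the aldehyde chain sits equatorial and gives the anti C7/C8 relationship (8S), while the double bond moves to the exocyclic α-methylene position and the vinylic bromide stays inert.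

Step 16
Reactants: 28 the Barbier adduct; 29 (2Z)-2-methylbut-2-enoic acid (angelic acid)
Product: 31 (1S,3E)-1-{(2S,3R)-2-[(1R)-2-bromo-1-{[tert-butyl(dimethyl)silyl]oxy}prop-2-en-1-yl]-4-methylidene-5-oxooxolan-3-yl}-3-methyl-6-[(triethylsilyl)oxy]hex-3-en-1-yl (2Z)-2-methylbut-2-enoate, via mixed anhydride 30 (not isolated)
Conditions: 29, 2,4,6-trichlorobenzoyl chloride, Et3N, toluene, rt; then 28, 80 °C
Reagents that add atoms: none
Why: Yamaguchi-type mixed-anhydride esterification run without DMAP (the usual protocol for angelates) acylates the hindered C8 hydroxyl with retention and without Z → E isomerisation to the tiglate, and it blocks lactone migration to O8.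

Step 17
Reactants: 31 the angelate TES ether
Product: 32 (1S,3E)-1-{(2S,3R)-2-[(1R)-2-bromo-1-{[tert-butyl(dimethyl)silyl]oxy}prop-2-en-1-yl]-4-methylidene-5-oxooxolan-3-yl}-6-hydroxy-3-methylhex-3-en-1-yl (2Z)-2-methylbut-2-enoate
Conditions: PPTS (cat.), MeOH/CH2Cl2, 0 °C
Reagents that add atoms: none
Why: Mild acid-catalysed methanolysis removes the primary TES ether much faster than the hindered secondary TBS ether; esters and lactone are untouched.

Step 18
Reactants: 32 the primary alcohol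
Product: 33 (1S,3E)-1-{(2S,3R)-2-[(1R)-2-bromo-1-{[tert-butyl(dimethyl)silyl]oxy}prop-2-en-1-yl]-4-methylidene-5-oxooxolan-3-yl}-3-methyl-6-oxohex-3-en-1-yl (2Z)-2-methylbut-2-enoate
Conditions: Dess–Martin periodinane, pyridine, CH2Cl2, 0 °C; used crude
Reagents that add atoms: none
Why: Dess–Martin oxidation gives the C3 aldehyde under near-neutral conditions, so the β,γ-olefin and the C6/C7 centres are not disturbed.

Step 19
Reactants: 33 the seco bromo-aldehyde
Product: 35 (3R,5S,6S,7R,8S)-5-{[tert-butyl(dimethyl)silyl]oxy}-3-hydroxy-8-[(2Z)-2-methylbut-2-enoyloxy]germacra-1(10)E,4(15),11(13)-trien-12,6-olide, via alkenylchromium 34 (not isolated)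
Conditions: CrCl2 (6 equiv), chiral oxazoline–sulfonamide ligand (Kishi type, enantiomer giving Si-face addition), Et3N, NiCl2(2,9-dimethyl-1,10-phenanthroline) (20 mol%), THF/MeCN, 0.002 M, rt, slow addition of 33
Reagents that add atoms: none
Why: Nozaki–Hiyama–Kishi macrocyclisation: zerovalent nickel inserts into the 2-bromoalkene, transmetalation gives the alkenyl species of trivalent chromium, which adds only to the aldehyde under high dilution to close the ten-membered ring, and the chiral sulfonamide on chromium delivers the alkenyl group to the Si face of the aldehyde, setting C3 as R.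

Step 20
Reactants: 35 the macrocyclic C3 alcohol
Product: 36 (3R,5S,6S,7R,8S)-3-acetoxy-5-{[tert-butyl(dimethyl)silyl]oxy}-8-[(2Z)-2-methylbut-2-enoyloxy]germacra-1(10)E,4(15),11(13)-trien-12,6-olide
Conditions: Ac2O, pyridine, DMAP (cat.), CH2Cl2, 0 °C
Reagents that add atoms: acetic anhydride CC(=O)OC(C)=O
Why: Acylation of the only free hydroxyl (C5 is silylated) with retention at C3.

Step 21
Reactants: 36 the C3 acetate
Product: 37 (3R,5S,6S,7R,8S)-3-acetoxy-5-hydroxy-8-[(2Z)-2-methylbut-2-enoyloxy]germacra-1(10)E,4(15),11(13)-trien-12,6-olide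
Conditions: HF·pyridine, pyridine, THF, 0 °C → rt
Reagents that add atoms: none
Why: Fluoride-mediated desilylation under buffered acidic conditions, where neither acyl migration (C3 → C5) nor Michael addition to the α-methylene lactone occurs; it is done before epoxidation so the epoxide never meets HF.

Step 22
Reactants: 37 the diene lactone
Product: 38 (1R,3R,5S,6S,7R,8S,10R)-3-acetoxy-1,10-epoxy-5-hydroxy-8-[(2Z)-2-methylbut-2-enoyloxy]germacra-4(15),11(13)-dien-12,6-olide (target)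
Conditions: mCPBA (1.1 equiv), CH2Cl2, −10 → 0 °C; aq Na2S2O3/NaHCO3 wash
Reagents that add atoms: 3-chloroperoxybenzoic acid OOC(=O)c1cccc(Cl)c1
Why: Prilezhaev epoxidation is selective for the only electron-rich olefin (the 4(15)-methylene is deactivated by two allylic C–O bonds, the other two are conjugated to carbonyls), and attack on the exposed outer face of the E-olefin of a 6α,12-trans-lactonised germacrene gives the 1β,10α-epoxide, i.e. 1R,10R, as with mCPBA on costunolide- and parthenolide-type lactones.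

**Compound list**

1 | prop-2-enal (acrolein) | C=CC=O | starting material
2 | 2,3-dibromopropanal | O=CC(Br)CBr | intermediate (not isolated)
3 | 2-bromoprop-2-enal | C=C(Br)C=O | intermediate
4 | prop-2-en-1-ol (allyl alcohol) | C=CCO | starting material
5 | 3-(methoxymethoxy)prop-1-ene | C=CCOCOC | intermediate
6 | [(2Z)-3-(methoxymethoxy)prop-2-en-1-yl]lithium | [Li]C/C=C\OCOC | intermediate (not isolated)
7 | bis(isopinocampheyl)[(2Z)-3-(methoxymethoxy)prop-2-en-1-yl]borane, Ipc groups from (−)-α-pinene | COCO/C=C\CB([C@H]1C[C@H]2C[C@@H]([C@@H]1C)C2(C)C)[C@H]1C[C@H]2C[C@@H]([C@@H]1C)C2(C)C | intermediate (not isolated)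
8 | (3R,4S)-2-bromo-4-(methoxymethoxy)hexa-1,5-dien-3-yl bis(isopinocampheyl)borinate | C=C[C@H](OCOC)[C@@H](OB([C@H]1C[C@H]2C[C@@H]([C@@H]1C)C2(C)C)[C@H]1C[C@H]2C[C@@H]([C@@H]1C)C2(C)C)C(Br)=C | intermediate (not isolated)
9 | (3R,4S)-2-bromo-4-(methoxymethoxy)hexa-1,5-dien-3-ol | C=C[C@H](OCOC)[C@@H](O)C(Br)=C | intermediate
10 | {[(3R,4S)-2-bromo-4-(methoxymethoxy)hexa-1,5-dien-3-yl]oxy}(tert-butyl)dimethylsilane | C=C[C@H](OCOC)[C@@H](O[Si](C)(C)C(C)(C)C)C(Br)=C | intermediate
11 | {[(3R,4S)-2-bromo-4-(bromomethoxy)hexa-1,5-dien-3-yl]oxy}(tert-butyl)dimethylsilane | C=C[C@H](OCBr)[C@@H](O[Si](C)(C)C(C)(C)C)C(Br)=C | intermediate (not isolated)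
12 | (3S,4R)-5-bromo-4-{[tert-butyl(dimethyl)silyl]oxy}hexa-1,5-dien-3-ol | C=C[C@H](O)[C@@H](O[Si](C)(C)C(C)(C)C)C(Br)=C | intermediate
13 | 2-(bromomethyl)prop-2-enoic acid | C=C(CBr)C(=O)O | starting material
14 | 2-(bromomethyl)prop-2-enoyl chloride | C=C(CBr)C(=O)Cl | intermediate
15 | (3S,4R)-5-bromo-4-{[tert-butyl(dimethyl)silyl]oxy}hexa-1,5-dien-3-yl 2-(bromomethyl)prop-2-enoate | C=C[C@H](OC(=O)C(=C)CBr)[C@@H](O[Si](C)(C)C(C)(C)C)C(Br)=C | intermediate
16 | (5S)-3-(bromomethyl)-5-[(1R)-2-bromo-1-{[tert-butyl(dimethyl)silyl]oxy}prop-2-en-1-yl]furan-2(5H)-one | O=C1O[C@@H](C=C1CBr)[C@@H](O[Si](C)(C)C(C)(C)C)C(Br)=C | intermediate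
17 | but-3-yn-1-ol | C#CCCO | starting material
18 | 1-[(but-3-yn-1-yloxy)methyl]-4-methoxybenzene | C#CCCOCc1ccc(OC)cc1 | intermediate
19 | {(1E)-4-[(4-methoxybenzyl)oxy]-2-methylbut-1-en-1-yl}dimethylalumane | C/C(CCOCc1ccc(OC)cc1)=C\[Al](C)C | intermediate (not isolated)
20 | 1-({[(3E)-4-iodo-3-methylbut-3-en-1-yl]oxy}methyl)-4-methoxybenzene | C/C(CCOCc1ccc(OC)cc1)=C\I | intermediate
21 | oxirane | C1CO1 | starting material
22 | {(1E)-4-[(4-methoxybenzyl)oxy]-2-methylbut-1-en-1-yl}lithium | C/C(CCOCc1ccc(OC)cc1)=C\[Li] | intermediate (not isolated)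
23 | (3E)-6-[(4-methoxybenzyl)oxy]-4-methylhex-3-en-1-ol | C/C(CCOCc1ccc(OC)cc1)=C\CCO | intermediate
24 | triethyl({(3E)-6-[(4-methoxybenzyl)oxy]-4-methylhex-3-en-1-yl}oxy)silane | C/C(CCOCc1ccc(OC)cc1)=C\CCO[Si](CC)(CC)CC | intermediate
25 | (3E)-3-methyl-6-[(triethylsilyl)oxy]hex-3-en-1-ol | C/C(CCO)=C\CCO[Si](CC)(CC)CC | intermediate
26 | (3E)-3-methyl-6-[(triethylsilyl)oxy]hex-3-enal | C/C(CC=O)=C\CCO[Si](CC)(CC)CC | intermediate
27 | allylindium dibromide derived from 16 (InBr2 in place of the allylic bromine) | O=C1O[C@@H](C=C1C[In](Br)Br)[C@@H](O[Si](C)(C)C(C)(C)C)C(Br)=C | intermediate (not isolated)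
28 | (4R,5S)-5-[(1R)-2-bromo-1-{[tert-butyl(dimethyl)silyl]oxy}prop-2-en-1-yl]-4-{(1S,3E)-1-hydroxy-3-methyl-6-[(triethylsilyl)oxy]hex-3-en-1-yl}-3-methylideneoxolan-2-one | C=C1C(=O)O[C@H]([C@@H](O[Si](C)(C)C(C)(C)C)C(Br)=C)[C@H]1[C@@H](O)C/C(C)=C/CCO[Si](CC)(CC)CC | intermediate
29 | (2Z)-2-methylbut-2-enoic acid (angelic acid) | C/C=C(/C)C(=O)O | starting material
30 | (2Z)-2-methylbut-2-enoic 2,4,6-trichlorobenzoic anhydride | C/C=C(/C)C(=O)OC(=O)c1c(Cl)cc(Cl)cc1Cl | intermediate (not isolated)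
31 | (1S,3E)-1-{(2S,3R)-2-[(1R)-2-bromo-1-{[tert-butyl(dimethyl)silyl]oxy}prop-2-en-1-yl]-4-methylidene-5-oxooxolan-3-yl}-3-methyl-6-[(triethylsilyl)oxy]hex-3-en-1-yl (2Z)-2-methylbut-2-enoate | C=C1C(=O)O[C@H]([C@@H](O[Si](C)(C)C(C)(C)C)C(Br)=C)[C@H]1[C@@H](OC(=O)/C(C)=C\C)C/C(C)=C/CCO[Si](CC)(CC)CC | intermediate
32 | (1S,3E)-1-{(2S,3R)-2-[(1R)-2-bromo-1-{[tert-butyl(dimethyl)silyl]oxy}prop-2-en-1-yl]-4-methylidene-5-oxooxolan-3-yl}-6-hydroxy-3-methylhex-3-en-1-yl (2Z)-2-methylbut-2-enoate | C=C1C(=O)O[C@H]([C@@H](O[Si](C)(C)C(C)(C)C)C(Br)=C)[C@H]1[C@@H](OC(=O)/C(C)=C\C)C/C(C)=C/CCO | intermediate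
33 | (1S,3E)-1-{(2S,3R)-2-[(1R)-2-bromo-1-{[tert-butyl(dimethyl)silyl]oxy}prop-2-en-1-yl]-4-methylidene-5-oxooxolan-3-yl}-3-methyl-6-oxohex-3-en-1-yl (2Z)-2-methylbut-2-enoate | C=C1C(=O)O[C@H]([C@@H](O[Si](C)(C)C(C)(C)C)C(Br)=C)[C@H]1[C@@H](OC(=O)/C(C)=C\C)C/C(C)=C/CC=O | intermediate
34 | alkenylchromium dichloride derived from 33 (CrCl2 in place of the vinylic bromine at C4) | C=C1C(=O)O[C@H]([C@@H](O[Si](C)(C)C(C)(C)C)C(=C)[Cr](Cl)Cl)[C@H]1[C@@H](OC(=O)/C(C)=C\C)C/C(C)=C/CC=O | intermediate (not isolated)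
35 | (3R,5S,6S,7R,8S)-5-{[tert-butyl(dimethyl)silyl]oxy}-3-hydroxy-8-[(2Z)-2-methylbut-2-enoyloxy]germacra-1(10)E,4(15),11(13)-trien-12,6-olide | C=C1C(=O)O[C@H]2[C@H]1[C@@H](OC(=O)/C(C)=C\C)C/C(C)=C/C[C@@H](O)C(=C)[C@@H]2O[Si](C)(C)C(C)(C)C | intermediate
36 | (3R,5S,6S,7R,8S)-3-acetoxy-5-{[tert-butyl(dimethyl)silyl]oxy}-8-[(2Z)-2-methylbut-2-enoyloxy]germacra-1(10)E,4(15),11(13)-trien-12,6-olide | C=C1C(=O)O[C@H]2[C@H]1[C@@H](OC(=O)/C(C)=C\C)C/C(C)=C/C[C@@H](OC(C)=O)C(=C)[C@@H]2O[Si](C)(C)C(C)(C)C | intermediate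
37 | (3R,5S,6S,7R,8S)-3-acetoxy-5-hydroxy-8-[(2Z)-2-methylbut-2-enoyloxy]germacra-1(10)E,4(15),11(13)-trien-12,6-olide | C=C1C(=O)O[C@H]2[C@H]1[C@@H](OC(=O)/C(C)=C\C)C/C(C)=C/C[C@@H](OC(C)=O)C(=C)[C@@H]2O | intermediate
38 | (1R,3R,5S,6S,7R,8S,10R)-3-acetoxy-1,10-epoxy-5-hydroxy-8-[(2Z)-2-methylbut-2-enoyloxy]germacra-4(15),11(13)-dien-12,6-olide (CNP0210054.2) | C=C1C(=O)O[C@H]2[C@H]1[C@@H](OC(=O)/C(C)=C\C)C[C@@]1(C)O[C@@H]1C[C@@H](OC(C)=O)C(=C)[C@@H]2O | target

**Step count and risks**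

Total step count: 22. Longest linear sequence: 14 steps (1, 3, 4, 5, 7, 8, 15–22; the eastern line 9–14, 15–22 is equally long).

Step 19 is the most likely to fail. The ten-membered closure uses a less reactive 2-bromoalkene, and the ring may override the chiral chromium ligand at C3. The fallback sets out from 33 and comes back at 35. The closure is run without ligand (CrCl2, NiCl2 cat., DMSO/THF, high dilution), which gives 35 together with the (3S)-epimeric macrocyclic alcohol F2. The mixture is oxidised with Dess–Martin periodinane to the macrocyclic α-methylene ketone F3. Corey–Bakshi–Shibata reduction with (S)-2-methyl-CBS-oxazaborolidine and BH3·SMe2 at −40 °C then sets C3 by reagent control (CH2 as small group, 1,1-disubstituted alkenyl as large group) and returns to 35.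

Step 15 is the next risk. The allylindium may react through an open transition state and give the wrong C8 configuration, and the free C8 alkoxide can translactonise. The fallback sets out from 16 (with 26) and comes back at 31. If the coupling delivers mainly the C8-epimeric homoallylic alcohol F1, it is esterified with angelic acid 29 under Mitsunobu conditions (PPh3, diisopropyl azodicarboxylate, toluene, 0 °C → rt). Inversion at C8 and installation of the angelate occur in one operation, rejoining the route at 31.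

Step 22 is the third risk. The facial selectivity rests on the macrocycle conformation, and the free C5 hydroxyl could direct some oxidant to the 4(15)-methylene. The fallback sets out from 32 and comes back at 38. The acyclic trisubstituted olefin of 32 is epoxidised under reagent control by Shi epoxidation (D-fructose-derived Shi ketone, Oxone (2KHSO5·KHSO4·K2SO4), K2CO3 buffer, MeCN/dimethoxymethane/H2O, 0 °C) to the (R,R)-epoxy alcohol F4. Dess–Martin oxidation gives the epoxy aldehyde F5. Ni/Cr macrocyclisation as in step 19 gives the epoxy macrocyclic alcohol F6. Acetylation gives the epoxy acetate F7. HF·pyridine buffered with pyridine then removes the silyl group to give 38.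

Further compounds
F1 | step 15 | (4R,5S)-5-[(1R)-2-bromo-1-{[tert-butyl(dimethyl)silyl]oxy}prop-2-en-1-yl]-4-{(1R,3E)-1-hydroxy-3-methyl-6-[(triethylsilyl)oxy]hex-3-en-1-yl}-3-methylideneoxolan-2-one | C=C1C(=O)O[C@H]([C@@H](O[Si](C)(C)C(C)(C)C)C(Br)=C)[C@H]1[C@H](O)C/C(C)=C/CCO[Si](CC)(CC)CC
F2 | step 19 | (3S,5S,6S,7R,8S)-5-{[tert-butyl(dimethyl)silyl]oxy}-3-hydroxy-8-[(2Z)-2-methylbut-2-enoyloxy]germacra-1(10)E,4(15),11(13)-trien-12,6-olide | C=C1C(=O)O[C@H]2[C@H]1[C@@H](OC(=O)/C(C)=C\C)C/C(C)=C/C[C@H](O)C(=C)[C@@H]2O[Si](C)(C)C(C)(C)C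
F3 | step 19 | (5S,6S,7R,8S)-5-{[tert-butyl(dimethyl)silyl]oxy}-8-[(2Z)-2-methylbut-2-enoyloxy]-3-oxogermacra-1(10)E,4(15),11(13)-trien-12,6-olide | C=C1C(=O)O[C@H]2[C@H]1[C@@H](OC(=O)/C(C)=C\C)C/C(C)=C/CC(=O)C(=C)[C@@H]2O[Si](C)(C)C(C)(C)C
F4 | step 22 | (1S)-1-{(2S,3R)-2-[(1R)-2-bromo-1-{[tert-butyl(dimethyl)silyl]oxy}prop-2-en-1-yl]-4-methylidene-5-oxooxolan-3-yl}-2-[(2R,3R)-3-(2-hydroxyethyl)-2-methyloxiran-2-yl]ethyl (2Z)-2-methylbut-2-enoate | C=C1C(=O)O[C@H]([C@@H](O[Si](C)(C)C(C)(C)C)C(Br)=C)[C@H]1[C@@H](OC(=O)/C(C)=C\C)C[C@@]1(C)O[C@@H]1CCO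
F5 | step 22 | (1S)-1-{(2S,3R)-2-[(1R)-2-bromo-1-{[tert-butyl(dimethyl)silyl]oxy}prop-2-en-1-yl]-4-methylidene-5-oxooxolan-3-yl}-2-[(2R,3R)-2-methyl-3-(2-oxoethyl)oxiran-2-yl]ethyl (2Z)-2-methylbut-2-enoate | C=C1C(=O)O[C@H]([C@@H](O[Si](C)(C)C(C)(C)C)C(Br)=C)[C@H]1[C@@H](OC(=O)/C(C)=C\C)C[C@@]1(C)O[C@@H]1CC=O
F6 | step 22 | (1R,3R,5S,6S,7R,8S,10R)-5-{[tert-butyl(dimethyl)silyl]oxy}-1,10-epoxy-3-hydroxy-8-[(2Z)-2-methylbut-2-enoyloxy]germacra-4(15),11(13)-dien-12,6-olide | C=C1C(=O)O[C@H]2[C@H]1[C@@H](OC(=O)/C(C)=C\C)C[C@@]1(C)O[C@@H]1C[C@@H](O)C(=C)[C@@H]2O[Si](C)(C)C(C)(C)C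
F7 | step 22 | (1R,3R,5S,6S,7R,8S,10R)-3-acetoxy-5-{[tert-butyl(dimethyl)silyl]oxy}-1,10-epoxy-8-[(2Z)-2-methylbut-2-enoyloxy]germacra-4(15),11(13)-dien-12,6-olide | C=C1C(=O)O[C@H]2[C@H]1[C@@H](OC(=O)/C(C)=C\C)C[C@@]1(C)O[C@@H]1C[C@@H](OC(C)=O)C(=C)[C@@H]2O[Si](C)(C)C(C)(C)C
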